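**Plan**

- Retrosynthesis: the two MOM ethers come off last; the C3–OH and C2–H bonds are cut back to isoflavone 15; O1–C8a and C2–C3 are cut together, opening ring C to the 2-fluorodeoxybenzoin 13 plus one formate carbon; C3–C4 is cut to two benzaldehydes (3 and 11); the prenyl–C3′ bond is cut to aldehyde 7.
- Forward: rings A and B are bought as benzaldehydes 1 and 6, the chain is joined at C3–C4 by olefination and hydrolysis (step 6), and ring C is closed in step 7 by C2–C3 and then O1–C8a bond formation.
- Enabling feature: the C4 carbonyl is ortho to C8a on ring A, so a fluorine at C8a is displaced by the enolate oxygen of a formyl group on C3 (Meisenheimer complex stabilised by C4=O); the other ortho carbon, C5, already carries its oxygen as a MOM ether.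
- Helpers: the fluorine (activating and leaving group) is lost in the event itself; the C2=C3 unsaturation it leaves is the handle for the last C–O bond; the MOM groups go in the final step.
- Stereochemistry: the only stereocentre, C3 (S), is set in step 8 by reagent-controlled oxygen transfer from an enantiopure camphor-derived N-sulfonyloxaziridine to the cyclic enolate formed by hydride addition to C2 of 15.

Key step: step 7

Assumption: the facial preference of the camphor-derived oxaziridine for enolate 16 is taken to follow the empirical model for 2-substituted 1-tetralone-type enolates, which points to the (−)-reagent for the (S)-alcohol; the (+)-reagent is the remedy if the sense proves opposite.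

**Route**

Step 1
Reactants: 1 2,6-difluoro-4-methoxybenzaldehyde
Product: 2 2-fluoro-6-hydroxy-4-methoxybenzaldehyde
Conditions: KOH (2.2 equiv), DMSO/H2O, 0 °C to rt; aq. HCl
Reagents that add atoms: potassium hydroxide [K+].[OH-]
Why: Nucleophilic aromatic substitution of one of the two equivalent ortho-fluorides, activated by the formyl group, should stop after one exchange because the phenoxide formed deactivates the ring.

Step 2
Reactants: 2 2-fluoro-6-hydroxy-4-methoxybenzaldehyde
Product: 3 2-fluoro-4-methoxy-6-(methoxymethoxy)benzaldehyde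
Conditions: NaH, MOMCl, DMF, 0 °C to rt
Reagents that add atoms: chloromethyl methyl ether COCCl
Why: Williamson-type O-alkylation of the sodium phenoxide protects the future 5-OH so that it can neither quench bases nor close ring C from the wrong side.

Step 3
Reactants: 3 2-fluoro-4-methoxy-6-(methoxymethoxy)benzaldehyde
Product: 5 diphenyl {[2-fluoro-4-methoxy-6-(methoxymethoxy)phenyl](phenylamino)methyl}phosphonate (racemic), via N-phenyl imine 4 (not isolated)
Conditions: PhNH2, (PhO)2P(O)H, i-PrOH, rt
Reagents that add atoms: aniline Nc1ccccc1; diphenyl phosphite O=[PH](Oc1ccccc1)Oc1ccccc1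
Why: Kabachnik–Fields reaction (imine formation, then addition of the H-phosphonate) turns the aldehyde carbon into an acyl-anion equivalent that will become C4.

Step 4
Reactants: 6 4-hydroxy-2-methoxybenzaldehyde
Product: 7 2-methoxy-4-(methoxymethoxy)benzaldehyde
Conditions: NaH, MOMCl, DMF, 0 °C to rt
Reagents that add atoms: chloromethyl methyl ether COCCl
Why: Williamson-type O-alkylation installs a MOM ether that protects the 4′-OH and serves as a directing group for the next step.

Step 5
Reactants: 7 2-methoxy-4-(methoxymethoxy)benzaldehyde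
Product: 11 2-methoxy-4-(methoxymethoxy)-3-(3-methylbut-2-en-1-yl)benzaldehyde, via lithium α-amino alkoxide 8 (not isolated), via ring-lithiated amino alkoxide 9 (not isolated), via prenylated amino alkoxide 10 (not isolated)
Conditions: N-methylpiperazine, n-BuLi, THF, −20 °C; then 7; n-BuLi/TMEDA, −20 to 0 °C; CuBr·SMe2 (10 mol%), prenyl bromide, −78 °C to rt; H2O
Reagents that add atoms: 1-bromo-3-methylbut-2-ene (prenyl bromide) CC(C)=CCBr
Why: Directed ortho-metalation with the aldehyde masked in situ as an α-amino alkoxide should take place at the carbon flanked by the OMe and OMOM groups (cooperative direction), and copper-catalysed allylic substitution at the primary carbon of prenyl bromide then gives the linear prenyl arene.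

Step 6
Reactants: 5 diphenyl {[2-fluoro-4-methoxy-6-(methoxymethoxy)phenyl](phenylamino)methyl}phosphonate; 11 2-methoxy-4-(methoxymethoxy)-3-(3-methylbut-2-en-1-yl)benzaldehyde
Product: 13 1-[2-fluoro-4-methoxy-6-(methoxymethoxy)phenyl]-2-[2-methoxy-4-(methoxymethoxy)-3-(3-methylbut-2-en-1-yl)phenyl]ethan-1-one, via N-phenyl enamine 12 (not isolated)
Conditions: Cs2CO3, THF/i-PrOH, rt; then 1 M aq. HCl, 0 °C
Reagents that add atoms: water O
Why: Horner–Wadsworth–Emmons olefination of the α-aminophosphonate anion with aldehyde 11 forms the C3–C4 bond as an enamine, and brief cold hydrolysis should give the deoxybenzoin with both MOM ethers intact.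

Step 7
Reactants: 13 1-[2-fluoro-4-methoxy-6-(methoxymethoxy)phenyl]-2-[2-methoxy-4-(methoxymethoxy)-3-(3-methylbut-2-en-1-yl)phenyl]ethan-1-one
Product: 15 7-methoxy-5-(methoxymethoxy)-3-[2-methoxy-4-(methoxymethoxy)-3-(3-methylbut-2-en-1-yl)phenyl]-4H-chromen-4-one, via sodium formyl-ketone enolate 14 (not isolated)
Conditions: HCO2Et, NaH (1.2 equiv), THF, 0 °C to rt; volatiles removed; DMF, 90 °C
Reagents that add atoms: ethyl formate CCOC=O
Why: Crossed Claisen condensation of the sodium enolate of 13 with ethyl formate puts the one-carbon unit C2 on C3 and leaves the chelated (Z)-enolate 14, whose formyl oxygen lies next to C8a; on heating, this oxygen adds to the fluorine-bearing carbon C8a to give a Meisenheimer complex whose charge is taken up by the C4 carbonyl, and loss of fluoride restores ring A and completes the aromatic pyranone ring C (addition–elimination, SNAr). The closest known reaction types are the chromone synthesis from 1-(2-fluoroaryl)-1,3-dicarbonyl compounds and its nitrogen analogue used for 4-quinolones. Ring C closes in a 6-exo mode at an sp2 carbon, the C8a–C8 bond of the arene taking the electron pair for the lifetime of the complex. No stereocentre is formed. The step needs O- and not C-attack and a single site of closure: the enolate carbon C3 cannot reach C8a, ring A carries only one fluorine, the other ortho oxygen is blocked as its MOM ether, ethanol and excess formate are removed before heating so that no alkoxide competes for C8a, and the aromatic ring formed makes the closure irreversible.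

Step 8
Reactants: 15 7-methoxy-5-(methoxymethoxy)-3-[2-methoxy-4-(methoxymethoxy)-3-(3-methylbut-2-en-1-yl)phenyl]-4H-chromen-4-one
Product: 17 (3S)-3-hydroxy-7-methoxy-5-(methoxymethoxy)-3-[2-methoxy-4-(methoxymethoxy)-3-(3-methylbut-2-en-1-yl)phenyl]chroman-4-one, via lithium enolate 16 (not isolated)
Conditions: LiBH(s-Bu)3 (1.1 equiv), THF, −78 °C; then (−)-[(8,8-dichlorocamphoryl)sulfonyl]oxaziridine (1.5 equiv), −78 to −40 °C; AcOH
Reagents that add atoms: (−)-[(8,8-dichlorocamphoryl)sulfonyl]oxaziridine (enantiomer derived from (1R)-(−)-10-camphorsulfonic acid) CC1(C)C2CCC13CS(=O)(=O)N4OC34C2(Cl)Cl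
Why: Conjugate hydride addition to C2 of the chromone gives the C3=C4 enolate 16 regiospecifically and without base, and Davis oxidation with the enantiopure N-sulfonyloxaziridine should then deliver oxygen to one face of C3 under reagent control (camphor skeleton), which sets the (S)-configured tertiary alcohol while leaving the prenyl alkene untouched.

Step 9
Reactants: 17 (3S)-3-hydroxy-7-methoxy-5-(methoxymethoxy)-3-[2-methoxy-4-(methoxymethoxy)-3-(3-methylbut-2-en-1-yl)phenyl]chroman-4-one
Product: 19 (3S)-3,5-dihydroxy-3-[4-hydroxy-2-methoxy-3-(3-methylbut-2-en-1-yl)phenyl]-7-methoxychroman-4-one (target), via 4′-mono-MOM ether 18 (not isolated)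
Conditions: HCl (1.25 M in MeOH), THF, 0 °C to rt
Reagents that add atoms: none
Why: Acid-catalysed acetal exchange (methanolysis) removes both aryl MOM ethers, the one peri to C4=O first, under conditions mild enough that the tertiary benzylic alcohol should not ionise and the prenyl group should not cyclise onto the 4′-OH, so C3 keeps its configuration.

**Compound list**

1 | 2,6-difluoro-4-methoxybenzaldehyde | COc1cc(F)c(C=O)c(F)c1 | starting material
2 | 2-fluoro-6-hydroxy-4-methoxybenzaldehyde | COc1cc(O)c(C=O)c(F)c1 | intermediate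
3 | 2-fluoro-4-methoxy-6-(methoxymethoxy)benzaldehyde | COCOc1cc(OC)cc(F)c1C=O | intermediate
4 | (E)-1-[2-fluoro-4-methoxy-6-(methoxymethoxy)phenyl]-N-phenylmethanimine | COCOc1cc(OC)cc(F)c1/C=N/c1ccccc1 | intermediate (not isolated)
5 | diphenyl {[2-fluoro-4-methoxy-6-(methoxymethoxy)phenyl](phenylamino)methyl}phosphonate (racemic) | COCOc1cc(OC)cc(F)c1C(Nc1ccccc1)P(=O)(Oc1ccccc1)Oc1ccccc1 | intermediate
6 | 4-hydroxy-2-methoxybenzaldehyde | COc1cc(O)ccc1C=O | starting material
7 | 2-methoxy-4-(methoxymethoxy)benzaldehyde | COCOc1ccc(C=O)c(OC)c1 | intermediate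
8 | lithium [2-methoxy-4-(methoxymethoxy)phenyl](4-methylpiperazin-1-yl)methanolate (racemic) | COCOc1ccc(C(O[Li])N2CCN(C)CC2)c(OC)c1 | intermediate (not isolated)
9 | compound 8 lithiated at ring carbon 3, between OMe and OMOM (racemic) | COCOc1ccc(C(O[Li])N2CCN(C)CC2)c(OC)c1[Li] | intermediate (not isolated)
10 | lithium [2-methoxy-4-(methoxymethoxy)-3-(3-methylbut-2-en-1-yl)phenyl](4-methylpiperazin-1-yl)methanolate (racemic) | COCOc1ccc(C(O[Li])N2CCN(C)CC2)c(OC)c1CC=C(C)C | intermediate (not isolated)
11 | 2-methoxy-4-(methoxymethoxy)-3-(3-methylbut-2-en-1-yl)benzaldehyde | COCOc1ccc(C=O)c(OC)c1CC=C(C)C | intermediate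
12 | N-{1-[2-fluoro-4-methoxy-6-(methoxymethoxy)phenyl]-2-[2-methoxy-4-(methoxymethoxy)-3-(3-methylbut-2-en-1-yl)phenyl]ethenyl}aniline (E/Z mixture in equilibrium with the ketimine) | COc1cc(F)c(C(Nc2ccccc2)=Cc2ccc(OCOC)c(CC=C(C)C)c2OC)c(OCOC)c1 | intermediate (not isolated)
13 | 1-[2-fluoro-4-methoxy-6-(methoxymethoxy)phenyl]-2-[2-methoxy-4-(methoxymethoxy)-3-(3-methylbut-2-en-1-yl)phenyl]ethan-1-one | COc1cc(F)c(C(=O)Cc2ccc(OCOC)c(CC=C(C)C)c2OC)c(OCOC)c1 | intermediate
14 | sodium (Z)-3-[2-fluoro-4-methoxy-6-(methoxymethoxy)phenyl]-2-[2-methoxy-4-(methoxymethoxy)-3-(3-methylbut-2-en-1-yl)phenyl]-3-oxoprop-1-en-1-olate | [Na+].[O-]/C=C(/c1ccc(OCOC)c(CC=C(C)C)c1OC)C(=O)c1c(F)cc(OC)cc1OCOC | intermediate (not isolated)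
15 | 7-methoxy-5-(methoxymethoxy)-3-[2-methoxy-4-(methoxymethoxy)-3-(3-methylbut-2-en-1-yl)phenyl]-4H-chromen-4-one | COc1cc(OCOC)c2c(c1)occ(-c1ccc(OCOC)c(CC=C(C)C)c1OC)c2=O | intermediate
16 | lithium 7-methoxy-5-(methoxymethoxy)-3-[2-methoxy-4-(methoxymethoxy)-3-(3-methylbut-2-en-1-yl)phenyl]-2H-chromen-4-olate | COc1cc(OCOC)c2c(c1)OCC(c1ccc(OCOC)c(CC=C(C)C)c1OC)=C2O[Li] | intermediate (not isolated)
17 | (3S)-3-hydroxy-7-methoxy-5-(methoxymethoxy)-3-[2-methoxy-4-(methoxymethoxy)-3-(3-methylbut-2-en-1-yl)phenyl]chroman-4-one | COc1cc(OCOC)c2c(c1)OC[C@@](O)(c1ccc(OCOC)c(CC=C(C)C)c1OC)C2=O | intermediate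
18 | (3S)-3,5-dihydroxy-7-methoxy-3-[2-methoxy-4-(methoxymethoxy)-3-(3-methylbut-2-en-1-yl)phenyl]chroman-4-one | COc1cc(O)c2c(c1)OC[C@@](O)(c1ccc(OCOC)c(CC=C(C)C)c1OC)C2=O | intermediate (not isolated)
19 | (3S)-3,5-dihydroxy-3-[4-hydroxy-2-methoxy-3-(3-methylbut-2-en-1-yl)phenyl]-7-methoxychroman-4-one | COc1cc(O)c2c(c1)OC[C@@](O)(c1ccc(O)c(CC=C(C)C)c1OC)C2=O | target

**Summary**

Total step count: 9. Longest linear sequence: 7 steps (steps 1, 2, 3, 6, 7, 8, 9).

Steps most likely to fail:

1. Step 7. The delocalised enolate oxygen is a weak nucleophile and ring A carries two oxygen donors, so fluoride displacement may be slow enough for loss of the formyl group (retro-Claisen) or attack of residual alkoxide on C8a to compete. Fallback, from 13 back to 15: 13 is heated with N,N-dimethylformamide dimethyl acetal (toluene, 100 °C) to give (E)-3-(dimethylamino)-1-[2-fluoro-4-methoxy-6-(methoxymethoxy)phenyl]-2-[2-methoxy-4-(methoxymethoxy)-3-(3-methylbut-2-en-1-yl)phenyl]prop-2-en-1-one F1. F1 is then treated with KOH in DMSO/H2O at 60–80 °C, where hydroxide replaces the dimethylamino group or the fluoride and the ring closes in whichever order is faster, to give 15.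

2. Step 8. Facial discrimination in the oxygen transfer may be poor or reversed for a lithium enolate that still carries the borane, and 1,2-reduction of the chromone may compete. Fallback, from 15 back to 17: 15 is reduced with LiBH(s-Bu)3 (THF, −78 °C) and quenched with aqueous NH4Cl to give racemic 7-methoxy-5-(methoxymethoxy)-3-[2-methoxy-4-(methoxymethoxy)-3-(3-methylbut-2-en-1-yl)phenyl]chroman-4-one F2. F2 is then hydroxylated catalytically under chiral phase-transfer conditions (N-(9-anthracenylmethyl)cinchoninium bromide or its cinchonidinium pseudo-enantiomer, air, P(OEt)3, 50% aq. KOH/toluene, 0 °C) to give 17.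

3. Step 5. Metalation may occur at the wrong ring carbon (C5 or C6), butyllithium may add to the masked aldehyde, or coupling may occur at the tertiary end of the allyl system. Fallback, from 7 back to 11: 7 is converted with HC(OMe)3 and catalytic p-TsOH in MeOH into 1-(dimethoxymethyl)-2-methoxy-4-(methoxymethoxy)benzene F3, an isolated acetal with no nitrogen that could steer the base to C6. F3 is lithiated with n-BuLi (THF, 0 °C) to [3-(dimethoxymethyl)-2-methoxy-6-(methoxymethoxy)phenyl]lithium F4, which is coupled with prenyl bromide (CuBr·SMe2 catalysis) to give 1-(dimethoxymethyl)-2-methoxy-4-(methoxymethoxy)-3-(3-methylbut-2-en-1-yl)benzene F5. F5 is hydrolysed with aqueous oxalic acid on silica gel to give 11.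

Further compounds
F1 | step 7 | (E)-3-(dimethylamino)-1-[2-fluoro-4-methoxy-6-(methoxymethoxy)phenyl]-2-[2-methoxy-4-(methoxymethoxy)-3-(3-methylbut-2-en-1-yl)phenyl]prop-2-en-1-one | CN(C)/C=C(\c1ccc(OCOC)c(CC=C(C)C)c1OC)C(=O)c1c(F)cc(OC)cc1OCOC
F2 | step 8 | 7-methoxy-5-(methoxymethoxy)-3-[2-methoxy-4-(methoxymethoxy)-3-(3-methylbut-2-en-1-yl)phenyl]chroman-4-one (racemic) | COc1cc(OCOC)c2c(c1)OCC(c1ccc(OCOC)c(CC=C(C)C)c1OC)C2=O
F3 | step 5 | 1-(dimethoxymethyl)-2-methoxy-4-(methoxymethoxy)benzene | COCOc1ccc(C(OC)OC)c(OC)c1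
F4 | step 5 | [3-(dimethoxymethyl)-2-methoxy-6-(methoxymethoxy)phenyl]lithium | COCOc1ccc(C(OC)OC)c(OC)c1[Li]
F5 | step 5 | 1-(dimethoxymethyl)-2-methoxy-4-(methoxymethoxy)-3-(3-methylbut-2-en-1-yl)benzene | COCOc1ccc(C(OC)OC)c(OC)c1CC=C(C)C
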